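**Retrosynthetic overview**
- The target is traced back to its 5,7-bis(methoxymethyl) ether; acetal cleavage is the last step.
- Ring C is opened across O1–C8a and C3–C4. An SNAr etherification and a carbene-catalyzed aldehyde–ketone benzoin addition, run in one flask, join a ring B hydroxymethyl ketone (O1, C2, C3) to a ring A ortho-fluoro benzaldehyde (C4, C4a, C8a).
- Enabling feature: ring C is a 3-hydroxychroman-4-one, an alpha-ketol in which the C3 carbinol is bonded to the C4 aryl ketone carbon and C4 sits ortho to the ether carbon C8a of ring A. One formyl group therefore both activates C8a–F for substitution and becomes the acyl anion equivalent at C4.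
- Ring B fragment: 1,3-dimethoxybenzene, by ortho-lithiation/prenylation, formylation and carbene-catalyzed hydroxymethylation. Ring A fragment: 5-fluororesorcinol, by formylation and MOM protection.
- Ring order: rings A and B are bought as benzene rings; ring C is the only ring formed, in step 6.

Key step: step 6

Assumption: the route is written for whichever antipode of the aminoindanol-derived triazolium salt delivers the (S)-carbinol; the two antipodes are equally available.

Step 1
Reactants: 1 1,3-dimethoxybenzene
Product: 3 1,3-dimethoxy-2-(3-methylbut-2-en-1-yl)benzene, via 2,6-dimethoxyphenyllithium 2 (not isolated)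
Conditions: n-BuLi, THF, 0 °C → rt; then prenyl bromide, 0 °C → rt
Reagents that add atoms: prenyl bromide (1-bromo-3-methylbut-2-ene), CC(C)=CCBr
Why: Directed ortho-metalation followed by SN2 alkylation: n-BuLi removes the C2 proton flanked by both methoxy groups (double coordination and inductive acidification), and the aryllithium should attack the primary carbon of prenyl bromide, giving the 2-prenyl arene with no stereocenter involved.

Step 2
Reactants: 3 1,3-dimethoxy-2-(3-methylbut-2-en-1-yl)benzene
Product: 5 2,4-dimethoxy-3-(3-methylbut-2-en-1-yl)benzaldehyde, via iminium salt 4 (not isolated)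
Conditions: POCl3, DMF, 0 → 40 °C; then H2O, 0 °C → rt
Reagents that add atoms: N,N-dimethylformamide (formyl carbon), CN(C)C=O; water (carbonyl oxygen), O
Why: Vilsmeier–Haack formylation: the chloroiminium ion should attack the ring carbon para to one methoxy and ortho to the other, the only activated site not flanked on both sides, while the isolated trisubstituted alkene is too weak a nucleophile to compete at this temperature.

Step 3
Reactants: 5 2,4-dimethoxy-3-(3-methylbut-2-en-1-yl)benzaldehyde
Product: 6 1-[2,4-dimethoxy-3-(3-methylbut-2-en-1-yl)phenyl]-2-hydroxyethan-1-one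
Conditions: paraformaldehyde, 3-benzyl-5-(2-hydroxyethyl)-4-methylthiazolium chloride (10 mol %), i-Pr2NEt, THF, 60 °C
Reagents that add atoms: formaldehyde (from paraformaldehyde), C=O
Why: Thiazolylidene-catalyzed crossed acyloin condensation (hydroxymethylation): the Breslow intermediate of the aryl aldehyde should add to the much more electrophilic formaldehyde, present in excess, so that the 1-aryl-2-hydroxyethanone results and no stereocenter is formed.

Step 4
Reactants: 7 5-fluororesorcinol (5-fluorobenzene-1,3-diol)
Product: 9 2-fluoro-4,6-dihydroxybenzaldehyde, via iminium salt 8 (not isolated)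
Conditions: POCl3, DMF, MeCN, −15 °C → rt; then H2O, 50 °C
Reagents that add atoms: N,N-dimethylformamide (formyl carbon), CN(C)C=O; water (carbonyl oxygen), O
Why: Vilsmeier–Haack formylation of a resorcinol: attack should occur para to one hydroxyl and ortho to the other, that is at either of the two equivalent carbons next to fluorine, as resorcinol and 5-alkylresorcinols are formylated at C4 and not between the hydroxyls.

Step 5
Reactants: 9 2-fluoro-4,6-dihydroxybenzaldehyde
Product: 10 2-fluoro-4,6-bis(methoxymethoxy)benzaldehyde
Conditions: MOMCl, K2CO3, acetone, rt → reflux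
Reagents that add atoms: chloromethyl methyl ether (MOMCl), COCCl
Why: Williamson-type O-alkylation with a chloromethyl ether: both phenols, including the one hydrogen-bonded to the formyl group, should be alkylated under carbonate in refluxing acetone, which removes the acidic protons whose phenoxides would shut down the SNAr of the key step.

Step 6
Reactants: 6 1-[2,4-dimethoxy-3-(3-methylbut-2-en-1-yl)phenyl]-2-hydroxyethan-1-one; 10 2-fluoro-4,6-bis(methoxymethoxy)benzaldehyde
Product: 12 (3S)-3-[2,4-dimethoxy-3-(3-methylbut-2-en-1-yl)phenyl]-3-hydroxy-5,7-bis(methoxymethoxy)-2,3-dihydro-4H-chromen-4-one, via keto aldehyde 11 (not isolated)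
Conditions: Cs2CO3 (1.2 equiv), DMSO, 45 °C, Ar; then toluene, cis-2-(pentafluorophenyl)-5a,10b-dihydro-4H,6H-indeno[2,1-b][1,2,4]triazolo[4,3-d][1,4]oxazin-2-ium tetrafluoroborate (15 mol %, the enantiomer that furnishes the (S)-carbinol), rt
Reagents that add atoms: none
Why: Proposed new method: a one-flask SNAr etherification/carbene-catalyzed crossed benzoin sequence is proposed, in which the cesium alkoxide of 6 first displaces fluoride at the ring A carbon ortho to the formyl group of 10 through a Meisenheimer adduct whose charge is taken up by that formyl group, giving keto aldehyde 11, and the triazolylidene added afterwards converts the formyl carbon of 11 into an enaminol (Breslow intermediate) that attacks the aryl ketone carbon and then releases the catalyst. The closest known reaction types are the carbonate-mediated SNAr of alpha-hydroxy ketones and of simple alcohols with ortho-fluoro benzonitriles and benzaldehydes, and the enantioselective aldehyde–ketone benzoin cyclization of 2-(2-aryl-2-oxoethoxy)benzaldehydes to 3-aryl-3-hydroxychroman-4-ones; what is new is running them as one operation on an electron-rich fluoro aldehyde. Ring C is the only ring closed, by a 6-exo-trig addition of the acyl anion equivalent at C4 onto the C3 ketone, after the O1–C8a bond has been made intermolecularly. The C3 stereocenter is set under catalyst control: the fused indane of the triazolylidene shields one face of the enaminol and a hydrogen bond from the enaminol OH to the ketone oxygen fixes which ketone face is attacked, so that the chosen antipode should give the (S)-carbinol. The step needs O-arylation to outrun enediolate chemistry of 6 and benzoin closure to outrun the five-membered aldol condensation of 11 to a 2-aroylbenzofuran (Rap–Stoermer pathway); the mild carbonate base at 45 °C, the single C–F bond and the low electrophilicity of the doubly ortho-oxygenated aldehyde toward enolates at room temperature should secure this, the carbene path being irreversible once the catalyst is present. The two MOM ethers keep ring A free of phenoxide charge, without which neither the SNAr nor the carbene addition would be feasible.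

Step 7
Reactants: 12 (3S)-3-[2,4-dimethoxy-3-(3-methylbut-2-en-1-yl)phenyl]-3-hydroxy-5,7-bis(methoxymethoxy)-2,3-dihydro-4H-chromen-4-one
Product: 13 (3S)-3-[2,4-dimethoxy-3-(3-methylbut-2-en-1-yl)phenyl]-3,5,7-trihydroxy-2,3-dihydro-4H-chromen-4-one
Conditions: HCl (3 M aq), MeOH, 40 °C
Reagents that add atoms: none
Why: Acid-catalyzed acetal exchange: methanol takes over the two methoxymethyl groups as dimethoxymethane, while the tertiary carbinol should survive because its cation would sit next to the C4 carbonyl, ring B carries no free phenol that could cyclize onto the prenyl group, and the quaternary stereocenter has no pathway to epimerize.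

**Compound list**
1 | 1,3-dimethoxybenzene | COc1cccc(OC)c1 | starting material
2 | 2,6-dimethoxyphenyllithium | [Li]c1c(OC)cccc1OC | intermediate
3 | 1,3-dimethoxy-2-(3-methylbut-2-en-1-yl)benzene | COc1cccc(OC)c1CC=C(C)C | intermediate
4 | N-{[2,4-dimethoxy-3-(3-methylbut-2-en-1-yl)phenyl]methylidene}-N-methylmethanaminium dichlorophosphate | C[N+](C)=Cc1ccc(OC)c(CC=C(C)C)c1OC.[O-]P(=O)(Cl)Cl | intermediate
5 | 2,4-dimethoxy-3-(3-methylbut-2-en-1-yl)benzaldehyde | COc1ccc(C=O)c(OC)c1CC=C(C)C | intermediate
6 | 1-[2,4-dimethoxy-3-(3-methylbut-2-en-1-yl)phenyl]-2-hydroxyethan-1-one | COc1ccc(C(=O)CO)c(OC)c1CC=C(C)C | intermediate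
7 | 5-fluororesorcinol (5-fluorobenzene-1,3-diol) | Oc1cc(O)cc(F)c1 | starting material
8 | N-[(2-fluoro-4,6-dihydroxyphenyl)methylidene]-N-methylmethanaminium dichlorophosphate | C[N+](C)=Cc1c(O)cc(O)cc1F.[O-]P(=O)(Cl)Cl | intermediate
9 | 2-fluoro-4,6-dihydroxybenzaldehyde | O=Cc1c(O)cc(O)cc1F | intermediate
10 | 2-fluoro-4,6-bis(methoxymethoxy)benzaldehyde | COCOc1cc(F)c(C=O)c(OCOC)c1 | intermediate
11 | 2-{2-[2,4-dimethoxy-3-(3-methylbut-2-en-1-yl)phenyl]-2-oxoethoxy}-4,6-bis(methoxymethoxy)benzaldehyde | COc1ccc(C(=O)COc2cc(OCOC)cc(OCOC)c2C=O)c(OC)c1CC=C(C)C | intermediate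
12 | (3S)-3-[2,4-dimethoxy-3-(3-methylbut-2-en-1-yl)phenyl]-3-hydroxy-5,7-bis(methoxymethoxy)-2,3-dihydro-4H-chromen-4-one | COc1ccc([C@]2(O)COc3cc(OCOC)cc(OCOC)c3C2=O)c(OC)c1CC=C(C)C | intermediate
13 | (3S)-3-[2,4-dimethoxy-3-(3-methylbut-2-en-1-yl)phenyl]-3,5,7-trihydroxy-2,3-dihydro-4H-chromen-4-one | COc1ccc([C@]2(O)COc3cc(O)cc(O)c3C2=O)c(OC)c1CC=C(C)C | target

**Step count and risks**
Total step count: 7. Longest linear sequence: 5 steps (steps 1, 2, 3, 6, 7).

Steps most likely to fail:

1. Step 6 (proposed new method). Fluoride displacement on the electron-rich ring may stay incomplete. The base may drive enolization and aldol condensation of the keto aldehyde before the carbene acts. Carbene addition to the doubly ortho-substituted aldehyde may be slow, with loss of enantioselectivity. The fallback uses known chemistry only, sets out from 6 and comes back at 11. An Appel bromination of 6 (CBr4, PPh3, CH2Cl2, 0 °C) should give 2-bromo-1-[2,4-dimethoxy-3-(3-methylbut-2-en-1-yl)phenyl]ethan-1-one F1. Commercial 2,4,6-trihydroxybenzaldehyde is protected at its two non-chelated hydroxyls (MOMCl, i-Pr2NEt, CH2Cl2, 0 °C) to 2-hydroxy-4,6-bis(methoxymethoxy)benzaldehyde F2. Williamson alkylation of F2 with F1 (K2CO3, acetone, rt) forms O1–C2 instead of O1–C8a and returns to the route at keto aldehyde 11, now isolated. Compound 11 is then cyclized to 12 as a separate, known aldehyde–ketone benzoin cyclization with the same triazolium salt and catalytic Et3N in toluene at rt.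

2. Step 3. Self-condensation of formaldehyde, a second hydroxymethylation of the product, or sluggish Breslow-intermediate formation from the ortho-substituted electron-rich aldehyde may erode the conversion. The fallback sets out from 5 and comes back at 6, replacing umpolung by a hydroxymethyl anion equivalent. (Methoxymethoxy)methyllithium F3 (from tributyl[(methoxymethoxy)methyl]stannane and n-BuLi, THF, −78 °C) is added to 5 to give racemic 1-[2,4-dimethoxy-3-(3-methylbut-2-en-1-yl)phenyl]-2-(methoxymethoxy)ethan-1-ol F4. Oxidation with Dess–Martin periodinane (NaHCO3, CH2Cl2, rt) gives 1-[2,4-dimethoxy-3-(3-methylbut-2-en-1-yl)phenyl]-2-(methoxymethoxy)ethan-1-one F5. Acetal cleavage (HCl, MeOH, 45 °C) then gives 6.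

3. Step 7. Acid may hydrate or hydrochlorinate the prenyl double bond, or promote loss of water from the tertiary carbinol toward the isoflavone. The fallback sets out from 9 and comes back at 13, replacing the acid-labile acetals by allyl ethers that are removed under neutral conditions. Compound 9 is bis-allylated (allyl bromide, K2CO3, DMF, rt) to 2-fluoro-4,6-bis(prop-2-en-1-yloxy)benzaldehyde F6. Union with 6 under the conditions of step 6 passes through 2-{2-[2,4-dimethoxy-3-(3-methylbut-2-en-1-yl)phenyl]-2-oxoethoxy}-4,6-bis(prop-2-en-1-yloxy)benzaldehyde F7 and should give (3S)-3-[2,4-dimethoxy-3-(3-methylbut-2-en-1-yl)phenyl]-3-hydroxy-5,7-bis(prop-2-en-1-yloxy)-2,3-dihydro-4H-chromen-4-one F8. Deallylation with Pd(PPh3)4 (5 mol %) and morpholine in THF at rt gives 13; the trisubstituted prenyl alkene is inert to this catalyst.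

**Further compounds**
F1 | step 6 | 2-bromo-1-[2,4-dimethoxy-3-(3-methylbut-2-en-1-yl)phenyl]ethan-1-one | COc1ccc(C(=O)CBr)c(OC)c1CC=C(C)C
F2 | step 6 | 2-hydroxy-4,6-bis(methoxymethoxy)benzaldehyde | COCOc1cc(O)c(C=O)c(OCOC)c1
F3 | step 3 | (methoxymethoxy)methyllithium | [Li]COCOC
F4 | step 3 | 1-[2,4-dimethoxy-3-(3-methylbut-2-en-1-yl)phenyl]-2-(methoxymethoxy)ethan-1-ol (racemic) | COCOCC(O)c1ccc(OC)c(CC=C(C)C)c1OC
F5 | step 3 | 1-[2,4-dimethoxy-3-(3-methylbut-2-en-1-yl)phenyl]-2-(methoxymethoxy)ethan-1-one | COCOCC(=O)c1ccc(OC)c(CC=C(C)C)c1OC
F6 | step 7 | 2-fluoro-4,6-bis(prop-2-en-1-yloxy)benzaldehyde | C=CCOc1cc(F)c(C=O)c(OCC=C)c1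
F7 | step 7 | 2-{2-[2,4-dimethoxy-3-(3-methylbut-2-en-1-yl)phenyl]-2-oxoethoxy}-4,6-bis(prop-2-en-1-yloxy)benzaldehyde | COc1ccc(C(=O)COc2cc(OCC=C)cc(OCC=C)c2C=O)c(OC)c1CC=C(C)C
F8 | step 7 | (3S)-3-[2,4-dimethoxy-3-(3-methylbut-2-en-1-yl)phenyl]-3-hydroxy-5,7-bis(prop-2-en-1-yloxy)-2,3-dihydro-4H-chromen-4-one | COc1ccc([C@]2(O)COc3cc(OCC=C)cc(OCC=C)c3C2=O)c(OC)c1CC=C(C)C
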